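Assumption: compounds 1, 5 and 9 (the lactone acid made from D-glutamic acid) are purchased. Locants in the "Why" lines follow the undecadiene chain of the target: C1 = carbinol next to the lactone, C6 = allylic carbinol, C11 = furyl CH2.

## Retrosynthetic overview

1. Target 20 ⇐ diol 19 (diacetylation) ⇐ bis-MOM lactone 18. Its quaternary carbon and lactone ring come from chelation-controlled MeMgBr addition to γ-keto ester 17, which lactonises in the same step.
2. 17 ⇐ hydroxy-lactone 14 (protect, open lactone, oxidise). The C1 carbinol of 14 comes from Felkin–Anh reduction of keto-lactone 13. The glutamic-acid centre sets C1, is then oxidised away, and C1 sets the quaternary centre (a stereochemical relay).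
3. 13 ⇐ β-keto ester 12 by a Carroll [3,3]-sigmatropic rearrangement, which forms the C2–C3 bond and the (E)-C4=C5 olefin.
4. 12 ⇐ allylic alcohol 8 + acyl Meldrum's acid 11 (from 9). 8 ⇐ methyl (S)-glycidate 5 (supplies C6) + vinyl iodide 4, then DIBAL/isopropenyl Grignard.
5. 4 ⇐ 2-(3-furyl)ethanol 1. Rings: the furan is purchased; the γ-lactone is purchased in 9, opened in step 12 and re-closed on the new quaternary carbon in step 14.

## Route

**Step 1**
Reactants: 1, 2-(furan-3-yl)ethanol
Product: 2, 3-(2-iodoethyl)furan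
Conditions: I2, PPh3, imidazole, CH2Cl2, 0 °C → rt
Reagents that add atoms: iodine, II
Why: Appel-type iodination of a primary alcohol under neutral conditions that the furan tolerates.

**Step 2**
Reactants: 2
Product: 3, 3-(pent-3-yn-1-yl)furan
Conditions: 1-propynyllithium, THF–DMPU, −78 °C → rt
Reagents that add atoms: 1-propynyllithium, [Li]C#CC
Why: SN2 alkylation of a lithium acetylide by a primary iodide, favoured over E2 in a dipolar cosolvent.

**Step 3**
Reactants: 3
Product: 4, 3-[(3E)-4-iodopent-3-en-1-yl]furan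
Conditions: Cp2Zr(H)Cl (2 equiv), THF, 45 °C; then I2, 0 °C
Reagents that add atoms: iodine, II
Why: Schwartz hydrozirconation is a syn addition; equilibration with excess reagent puts Zr on the methyl-bearing carbon (expect about 9:1), and iodinolysis with retention gives the (E)-2-iodoalkene.

**Step 4**
Reactants: 4; 5, methyl (2S)-oxirane-2-carboxylate
Product: 6, methyl (2S,4E)-7-(furan-3-yl)-2-hydroxy-4-methylhept-4-enoate
Conditions: t-BuLi (2 equiv), Et2O, −78 °C; MgBr2·OEt2; CuI (10 mol %); then 5, −78 → −30 °C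
Reagents that add atoms: none
Why: I/Li exchange with retention of olefin geometry, then Cu-catalysed opening of the glycidate at its CH2 terminus, which leaves the purchased C–O stereocentre (future C6, S) untouched.

**Step 5**
Reactants: 6
Product: 7, methyl (2S,4E)-7-(furan-3-yl)-2-(methoxymethoxy)-4-methylhept-4-enoate
Conditions: MOMCl, i-Pr2NEt, Bu4NI (cat.), CH2Cl2, 0 °C → rt
Reagents that add atoms: chloromethyl methyl ether, COCCl
Why: Williamson-type acetal protection; MOM survives every later organometallic, thermal and basic step.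

**Step 6**
Reactants: 7
Product: 8, (3RS,4S,6E)-9-(furan-3-yl)-4-(methoxymethoxy)-2,6-dimethylnona-1,6-dien-3-ol
Conditions: DIBAL-H, CH2Cl2, −78 °C; then isopropenylmagnesium bromide, THF, −78 → 0 °C
Reagents that add atoms: isopropenylmagnesium bromide, CC(=C)[Mg]Br
Why: Half-reduction of the α-alkoxy ester to its chelated aluminium hemiacetal and in situ Grignard addition; the new carbinol is formed as a mixture, which does not matter because it is erased in step 9.

**Step 7**
Reactants: 9, (2R)-5-oxotetrahydrofuran-2-carboxylic acid; 10, Meldrum's acid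
Product: 11, 5-{hydroxy[(2R)-5-oxotetrahydrofuran-2-yl]methylidene}-2,2-dimethyl-1,3-dioxane-4,6-dione
Conditions: DCC, DMAP, CH2Cl2, 0 °C → rt
Reagents that add atoms: none
Why: Standard C-acylation of Meldrum's acid by an activated acid (Oikawa–Yonemitsu); the α-acyloxy stereocentre is retained.

**Step 8**
Reactants: 8; 11
Product: 12, (3RS,4S,6E)-9-(furan-3-yl)-4-(methoxymethoxy)-2,6-dimethylnona-1,6-dien-3-yl 3-oxo-3-[(2R)-5-oxotetrahydrofuran-2-yl]propanoate
Conditions: PhMe, 90 °C (−acetone, −CO2)
Reagents that add atoms: none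
Why: Thermolysis of the acyl Meldrum's acid gives an acylketene that the secondary allylic alcohol traps as its β-keto ester.

**Step 9 (key step)**
Reactants: 12
Product: 13, (5R)-5-[(4E,6S,8E)-11-(furan-3-yl)-6-(methoxymethoxy)-4,8-dimethylundeca-4,8-dienoyl]dihydrofuran-2(3H)-one
Conditions: mesitylene, 160 °C, sealed tube (−CO2)
Reagents that add atoms: none
Why: Carroll (decarboxylative Claisen) [3,3]-sigmatropic rearrangement of the enol form through a chair transition state with the C6-bearing group equatorial; it forms the C2–C3 bond and the (E)-C4=C5 trisubstituted olefin, and the β-keto acid then loses CO2.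

**Step 10**
Reactants: 13
Product: 14, (5R)-5-[(1R,4E,6S,8E)-11-(furan-3-yl)-1-hydroxy-6-(methoxymethoxy)-4,8-dimethylundeca-4,8-dien-1-yl]dihydrofuran-2(3H)-one
Conditions: L-Selectride, THF, −78 °C
Reagents that add atoms: none
Why: Felkin–Anh reduction with the lactone C–O bond anti to the bulky hydride gives the threo (1R) alcohol (expect about 9:1), controlled by the purchased lactone centre; the ketone reacts before the lactone at −78 °C.

**Step 11**
Reactants: 14
Product: 15, (5R)-5-[(1R,4E,6S,8E)-11-(furan-3-yl)-1,6-bis(methoxymethoxy)-4,8-dimethylundeca-4,8-dien-1-yl]dihydrofuran-2(3H)-one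
Conditions: MOMCl, i-Pr2NEt, Bu4NI, CH2Cl2, 40 °C
Reagents that add atoms: chloromethyl methyl ether, COCCl
Why: Acetal protection of the C1 alcohol; MOM is chosen because it chelates magnesium in step 14.

**Step 12**
Reactants: 15
Product: 16, methyl (4R,5R,8E,10S,12E)-15-(furan-3-yl)-4-hydroxy-5,10-bis(methoxymethoxy)-8,12-dimethylpentadeca-8,12-dienoate
Conditions: KOH, MeOH/H2O, rt; evaporate; MeI, DMF, 0 °C (used crude)
Reagents that add atoms: hydroxide/water, O; iodomethane, CI
Why: Saponification of the lactone followed by irreversible O-alkylation of the carboxylate frees the ring carbinol as a γ-hydroxy methyl ester without touching C1.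

**Step 13**
Reactants: 16
Product: 17, methyl (5R,8E,10S,12E)-15-(furan-3-yl)-5,10-bis(methoxymethoxy)-8,12-dimethyl-4-oxopentadeca-8,12-dienoate
Conditions: Dess–Martin periodinane, NaHCO3, CH2Cl2, 0 °C → rt
Reagents that add atoms: none
Why: Buffered Dess–Martin oxidation gives the α-MOM-oxy ketone without epimerising C1 (C5 of 17); the original glutamic-acid centre is removed here after doing its job.

**Step 14**
Reactants: 17
Product: 18, (5S)-5-[(1R,4E,6S,8E)-11-(furan-3-yl)-1,6-bis(methoxymethoxy)-4,8-dimethylundeca-4,8-dien-1-yl]-5-methyldihydrofuran-2(3H)-one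
Conditions: MeMgBr (1.3 equiv), Et2O/CH2Cl2, −78 → 0 °C; aq NH4Cl
Reagents that add atoms: methylmagnesium bromide, C[Mg]Br
Why: Cram-chelate Grignard addition: Mg bridges the ketone and the α-OMOM oxygen and methyl adds anti to the C2 chain, giving the (S) quaternary carbinol (anti to C1–O); the alkoxide then closes onto the methyl ester to re-form the γ-lactone.

**Step 15**
Reactants: 18
Product: 19, (5S)-5-[(1R,4E,6S,8E)-11-(furan-3-yl)-1,6-dihydroxy-4,8-dimethylundeca-4,8-dien-1-yl]-5-methyldihydrofuran-2(3H)-one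
Conditions: ZnBr2, n-PrSH, CH2Cl2, 0 °C
Reagents that add atoms: none
Why: Mild Lewis acid/thiol cleavage of both MOM acetals, avoiding protic acid that could damage the furan or ionise the allylic alcohol.

**Step 16**
Reactants: 19
Product: 20, Irciformonin F, (1R,4E,6S,8E)-11-(furan-3-yl)-4,8-dimethyl-1-[(2S)-2-methyl-5-oxotetrahydrofuran-2-yl]undeca-4,8-diene-1,6-diyl diacetate
Conditions: Ac2O, pyridine, DMAP (cat.), CH2Cl2, rt
Reagents that add atoms: acetic anhydride, CC(=O)OC(C)=O
Why: DMAP-catalysed acetylation of both secondary alcohols; no stereocentre is touched.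

## Compound list

1 | 2-(furan-3-yl)ethanol | OCCc1ccoc1 | starting material
2 | 3-(2-iodoethyl)furan | ICCc1ccoc1 | intermediate
3 | 3-(pent-3-yn-1-yl)furan | CC#CCCc1ccoc1 | intermediate
4 | 3-[(3E)-4-iodopent-3-en-1-yl]furan | C/C(I)=C\CCc1ccoc1 | intermediate
5 | methyl (2S)-oxirane-2-carboxylate | COC(=O)[C@@H]1CO1 | starting material
6 | methyl (2S,4E)-7-(furan-3-yl)-2-hydroxy-4-methylhept-4-enoate | COC(=O)[C@@H](O)C/C(C)=C/CCc1ccoc1 | intermediate
7 | methyl (2S,4E)-7-(furan-3-yl)-2-(methoxymethoxy)-4-methylhept-4-enoate | COC(=O)[C@@H](OCOC)C/C(C)=C/CCc1ccoc1 | intermediate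
8 | (3RS,4S,6E)-9-(furan-3-yl)-4-(methoxymethoxy)-2,6-dimethylnona-1,6-dien-3-ol | C=C(C)C(O)[C@@H](OCOC)C/C(C)=C/CCc1ccoc1 | intermediate
9 | (2R)-5-oxotetrahydrofuran-2-carboxylic acid | OC(=O)[C@H]1CCC(=O)O1 | starting material
10 | Meldrum's acid | CC1(C)OC(=O)CC(=O)O1 | starting material
11 | 5-{hydroxy[(2R)-5-oxotetrahydrofuran-2-yl]methylidene}-2,2-dimethyl-1,3-dioxane-4,6-dione | CC1(C)OC(=O)C(=C(O)[C@H]2CCC(=O)O2)C(=O)O1 | intermediate
12 | allyl β-keto ester of 8 | C=C(C)C(OC(=O)CC(=O)[C@H]1CCC(=O)O1)[C@@H](OCOC)C/C(C)=C/CCc1ccoc1 | intermediate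
13 | (5R)-5-[(4E,6S,8E)-11-(furan-3-yl)-6-(methoxymethoxy)-4,8-dimethylundeca-4,8-dienoyl]dihydrofuran-2(3H)-one | O=C(CC/C(C)=C/[C@@H](OCOC)C/C(C)=C/CCc1ccoc1)[C@H]1CCC(=O)O1 | intermediate
14 | (5R)-5-[(1R,4E,6S,8E)-1-hydroxy-6-MOM-oxy side chain]dihydrofuran-2(3H)-one | O[C@H](CC/C(C)=C/[C@@H](OCOC)C/C(C)=C/CCc1ccoc1)[C@H]1CCC(=O)O1 | intermediate
15 | (5R)-5-[(1R,4E,6S,8E)-1,6-bis-MOM-oxy side chain]dihydrofuran-2(3H)-one | COCO[C@H](CC/C(C)=C/[C@@H](OCOC)C/C(C)=C/CCc1ccoc1)[C@H]1CCC(=O)O1 | intermediate
16 | methyl (4R,5R,8E,10S,12E)-15-(furan-3-yl)-4-hydroxy-5,10-bis(methoxymethoxy)-8,12-dimethylpentadeca-8,12-dienoate | COC(=O)CC[C@@H](O)[C@H](OCOC)CC/C(C)=C/[C@@H](OCOC)C/C(C)=C/CCc1ccoc1 | intermediate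
17 | methyl (5R,8E,10S,12E)-15-(furan-3-yl)-5,10-bis(methoxymethoxy)-8,12-dimethyl-4-oxopentadeca-8,12-dienoate | COC(=O)CCC(=O)[C@H](OCOC)CC/C(C)=C/[C@@H](OCOC)C/C(C)=C/CCc1ccoc1 | intermediate
18 | (5S)-5-[(1R,4E,6S,8E)-1,6-bis-MOM-oxy side chain]-5-methyldihydrofuran-2(3H)-one | COCO[C@H](CC/C(C)=C/[C@@H](OCOC)C/C(C)=C/CCc1ccoc1)[C@]1(C)CCC(=O)O1 | intermediate
19 | (5S)-5-[(1R,4E,6S,8E)-11-(furan-3-yl)-1,6-dihydroxy-4,8-dimethylundeca-4,8-dien-1-yl]-5-methyldihydrofuran-2(3H)-one | O[C@H](CC/C(C)=C/[C@@H](O)C/C(C)=C/CCc1ccoc1)[C@]1(C)CCC(=O)O1 | intermediate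
20 | Irciformonin F | CC(=O)O[C@H](/C=C(\C)CC[C@@H](OC(C)=O)[C@]1(C)CCC(=O)O1)C/C(C)=C/CCc1ccoc1 | target

## Summary

Total steps: 16. Longest linear sequence: 15 (steps 1–6 and 8–16; step 7 is a one-step side branch).

Steps most likely to fail:

1. **Step 9, thermal Carroll rearrangement.** It needs about 160 °C, and the stereocentre α to the ketone in 12/13 could erode; that centre controls step 10. Fallback: run a Johnson orthoester Claisen on 8 (MeC(OEt)3, cat. EtCO2H, 140 °C) to get the γ,δ-unsaturated ester, C-acylate its lithium enolate with the acid chloride of 9, then hydrolyse and decarboxylate to the same ketone 13.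
2. **Step 4, vinyl-metal generation and glycidate opening.** t-BuLi may deprotonate the furan α-position, and the organometallic may attack the ester. Fallback: open tert-butyldimethylsilyl (S)-glycidyl ether (no ester present) with the vinyllithium/BF3·OEt2, then MOM-protect, desilylate and oxidise the primary alcohol to the α-MOM-oxy aldehyde for isopropenyl addition.
3. **Step 12, lactone opening.** The γ-hydroxy ester 16 can relactonise before it is oxidised. Fallback: open 15 with Me2AlNMe2 to the hydroxy dimethylamide, which cannot relactonise under neutral conditions; oxidise, add MeMgBr, then close the lactone with mild acid.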